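The target is the γ-hydroxylated Diels–Alder dimer of a single xanthanolide, so one monomer is built and dimerized. Its cycloheptane ring (xanthane C1, C5–C10) is made by a Lewis acid-mediated formal (4+3) cycloaddition: a 2-silyloxydiene supplies C9–C10–C1–C5 and 2-(triethylsilyloxy)acrolein, a 2-oxyallyl cation equivalent, supplies C6–C7–C8, so the C5–C6 and C8–C9 ring bonds form in one operation. The step exploits the heteroatom pattern of that ring: oxygen on C8, a ketone at C7 next to it as the anchor for the lactone carbons, and a masked C1 carbonyl in 1,4-relation to C7. Wittig olefination, CBS reduction and directed hydrogenation set the trans-lactone; Heck coupling, dimerization and dienolate oxygenation complete the route.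

Key step: step 4

Remark on the chemistry: xanthane numbering is used throughout (ring C1, C5–C10; lactone C11–C13 across C7/C8; methyl C14 on C10; side chain C2–C4 and C15 on C1; primes for the half that reacts as dienophile). The configuration written in the SMILES (7S,8R,10S in each half, with 1R,5S,11′R) is taken as the target; both halves are then the same monomer, with trans-fused lactone and the C10 methyl cis to the C8–O bond.

Step 1
Reactants: 1 3-methylbut-3-en-2-one
Product: 2 3-methyl-2-[tri(propan-2-yl)silyloxy]buta-1,3-diene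
Conditions: i-Pr3SiOTf, Et3N, CH2Cl2, 0 °C
Reagents that add atoms: triisopropylsilyl trifluoromethanesulfonate, CC(C)[Si](C(C)C)(C(C)C)OS(=O)(=O)C(F)(F)F
Why: Silyl enol ether formation by soft enolization of the only enolizable position (the acetyl methyl, future C5) should give the 2-silyloxydiene, and no stereocenter is formed.

Step 2
Reactants: 3 2,2-dimethyl-1,3-dioxan-5-one
Product: 4 2,2-dimethyl-5-(triethylsilyloxy)-4H-1,3-dioxine
Conditions: Et3SiOTf, Et3N, CH2Cl2, 0 °C to rt
Reagents that add atoms: triethylsilyl trifluoromethanesulfonate, CC[Si](CC)(CC)OS(=O)(=O)C(F)(F)F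
Why: Silyl enol ether formation of a symmetrical ketone can give only one enol ether, and no stereocenter is formed.

Step 3
Reactants: 4 2,2-dimethyl-5-(triethylsilyloxy)-4H-1,3-dioxine
Product: 5 2-(triethylsilyloxy)prop-2-enal
Conditions: toluene, 110 °C
Reagents that add atoms: none
Why: Thermal retro-hetero-Diels–Alder reaction (cycloreversion) of the 4H-1,3-dioxine should expel acetone and release the 2-silyloxyacrolein.

Step 4
Reactants: 2 3-methyl-2-[tri(propan-2-yl)silyloxy]buta-1,3-diene; 5 2-(triethylsilyloxy)prop-2-enal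
Product: 7 4-methyl-2-(triethylsilyloxy)-5-[tri(propan-2-yl)silyloxy]cyclohept-4-en-1-one (racemic), via Diels–Alder aldehyde 6 (not isolated)
Conditions: Sc(OTf)3 (10 mol %), CH2Cl2, −78 to 0 °C
Reagents that add atoms: none
Why: Sc(OTf)3 activates the aldehyde of 5, which then acts as a 2-oxyallyl cation equivalent: the nucleophilic CH2 terminus C5 of the silyl enol ether in 2 bonds to C6, the other diene terminus C9 is captured first by C7 to give the para Diels–Alder aldehyde 6, and a 1,2-shift of C9 from C7 to the metal-bound aldehyde carbon C8 with O-to-O transfer of the triethylsilyl group then gives 7, so that C5–C6 and C8–C9 are both made in this operation. The closest known reaction type is the Lewis acid-promoted (4+3) cycloaddition of 2-(trialkylsilyloxy)acroleins with 1,3-dienes, which runs as a tandem Diels–Alder reaction and α-ketol ring expansion. A six-membered ring is closed by the (4+2) event and is enlarged to the seven-membered ring by the suprafacial 1,2-shift that inserts C8 between C7 and C9. The only new stereocenter of 7, C8, is not controlled here (racemate) and is reset under reagent control in steps 7 and 8. The step needs the para orientation (C5 to C6), which the C1 silyloxy group secures by polarizing the diene, and migration of C9 in preference to C6, which the allylic, enol ether-conjugated character of C9 secures. The hindered triisopropylsilyl enol ether C1=C10 should survive the catalytic Lewis acid and keeps C1 masked.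

Step 5
Reactants: 7 4-methyl-2-(triethylsilyloxy)-5-[tri(propan-2-yl)silyloxy]cyclohept-4-en-1-one (racemic); 8 ethyl 2-(triphenyl-λ5-phosphanylidene)acetate
Product: 9 ethyl (2E)-2-[4-methyl-2-(triethylsilyloxy)-5-[tri(propan-2-yl)silyloxy]cyclohept-4-en-1-ylidene]acetate (racemic)
Conditions: toluene, 90 °C
Reagents that add atoms: none
Why: Wittig olefination of the α-oxygenated C7 ketone with a stabilized ylide under neutral conditions should install C11 and C12 with the ester turned away from the bulky C8 silyloxy carbon (E), the isomer that cannot lactonize prematurely.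

Step 6
Reactants: 9 ethyl (2E)-2-[4-methyl-2-(triethylsilyloxy)-5-[tri(propan-2-yl)silyloxy]cyclohept-4-en-1-ylidene]acetate (racemic)
Product: 10 ethyl (2E)-2-[2-hydroxy-4-methyl-5-[tri(propan-2-yl)silyloxy]cyclohept-4-en-1-ylidene]acetate (racemic)
Conditions: HF·pyridine, pyridine, THF, 0 °C
Reagents that add atoms: none
Why: Selective desilylation should occur because buffered fluoride cleaves the secondary triethylsilyl ether far faster than the hindered triisopropylsilyl enol ether.

Step 7
Reactants: 10 ethyl (2E)-2-[2-hydroxy-4-methyl-5-[tri(propan-2-yl)silyloxy]cyclohept-4-en-1-ylidene]acetate (racemic)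
Product: 11 ethyl (2E)-2-[4-methyl-2-oxo-5-[tri(propan-2-yl)silyloxy]cyclohept-4-en-1-ylidene]acetate
Conditions: MnO2 (20 equiv), CH2Cl2, rt
Reagents that add atoms: none
Why: Allylic alcohol oxidation under neutral conditions should give the achiral enone, erasing the uncontrolled C8 stereocenter while the silyl enol ether keeps C1 masked.

Step 8
Reactants: 11 ethyl (2E)-2-[4-methyl-2-oxo-5-[tri(propan-2-yl)silyloxy]cyclohept-4-en-1-ylidene]acetate
Product: 12 ethyl (2E)-2-[(2R)-2-hydroxy-4-methyl-5-[tri(propan-2-yl)silyloxy]cyclohept-4-en-1-ylidene]acetate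
Conditions: (S)-1-methyl-3,3-diphenyltetrahydro-1H,3H-pyrrolo[1,2-c][1,3,2]oxazaborole (20 mol %), BH3·SMe2, THF, −30 °C; then MeOH
Reagents that add atoms: none
Why: Corey–Bakshi–Shibata reduction should deliver hydride 1,2 to the enone with the alkylidene carbon C7 as the large and C9H2 as the small substituent, so that the (S)-catalyst sets the 8R carbinol under reagent control.

Step 9
Reactants: 12 ethyl (2E)-2-[(2R)-2-hydroxy-4-methyl-5-[tri(propan-2-yl)silyloxy]cyclohept-4-en-1-ylidene]acetate
Product: 13 ethyl 2-[(1S,2R)-2-hydroxy-4-methyl-5-[tri(propan-2-yl)silyloxy]cyclohept-4-en-1-yl]acetate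
Conditions: [Ir(cod)(PCy3)(py)]PF6 (5 mol %), H2 (1 atm), CH2Cl2, rt
Reagents that add atoms: none
Why: Hydroxyl-directed hydrogenation with the cationic iridium catalyst should add hydrogen to C7 from the face of the C8 hydroxyl, which places the C7–C11 bond trans to the C8–O bond (7S), while the tetrasubstituted silyl enol ether is left alone.

Step 10
Reactants: 13 ethyl 2-[(1S,2R)-2-hydroxy-4-methyl-5-[tri(propan-2-yl)silyloxy]cyclohept-4-en-1-yl]acetate
Product: 15 (3aS,7S,8aR)-7-methyl-3a,4,5,7,8,8a-hexahydro-2H-cyclohepta[b]furan-2,6(3H)-dione (trans-fused keto lactone), via keto hydroxy ester 14 (not isolated)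
Conditions: 2 M aq. HCl, THF, 40 °C; then DBU (0.2 equiv), CH2Cl2, rt
Reagents that add atoms: none
Why: Acid hydrolysis of the silyl enol ether and acid-catalysed lactonization should give the trans-fused keto lactone, and enolization towards C10 should equilibrate that center to the epimer with the methyl pseudo-equatorial, cis to the equatorial C8–O bond (10S).

Step 11
Reactants: 15 (3aS,7S,8aR)-7-methyl-3a,4,5,7,8,8a-hexahydro-2H-cyclohepta[b]furan-2,6(3H)-dione
Product: 16 (3aS,7S,8aR)-7-methyl-2-oxo-3,3a,4,7,8,8a-hexahydro-2H-cyclohepta[b]furan-6-yl trifluoromethanesulfonate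
Conditions: KN(SiMe3)2 (1.05 equiv), THF, −78 °C; then PhNTf2, −78 to 0 °C
Reagents that add atoms: N-phenylbis(trifluoromethanesulfonimide), O=S(=O)(N(c1ccccc1)S(=O)(=O)C(F)(F)F)C(F)(F)F
Why: Kinetic enolization of the ketone (more acidic than the lactone) at the less hindered C5 methylene and O-triflation should give the C1=C5 enol triflate without touching the C10 stereocenter.

Step 12
Reactants: 16 (3aS,7S,8aR)-7-methyl-2-oxo-3,3a,4,7,8,8a-hexahydro-2H-cyclohepta[b]furan-6-yl trifluoromethanesulfonate
Product: 19 (3aS,7S,8aR)-7-methyl-3-methylidene-2-oxo-3,3a,4,7,8,8a-hexahydro-2H-cyclohepta[b]furan-6-yl trifluoromethanesulfonate, via Mannich base 17 (not isolated), via ammonium iodide 18 (not isolated)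
Conditions: LiN(i-Pr)2 (1.1 equiv), THF, −78 °C; Eschenmoser's salt, −78 to 0 °C; then MeI, MeOH, rt; then aq. NaHCO3, CH2Cl2, rt
Reagents that add atoms: N,N-dimethylmethylideneammonium iodide (Eschenmoser's salt), C=[N+](C)C.[I-]
Why: Mannich reaction of the lactone enolate, quaternization and β-elimination (α-methylenation of a lactone) should install C13 as the exocyclic methylene, and the transient C11 stereocenter disappears.

Step 13
Reactants: 19 (3aS,7S,8aR)-7-methyl-3-methylidene-2-oxo-3,3a,4,7,8,8a-hexahydro-2H-cyclohepta[b]furan-6-yl trifluoromethanesulfonate; 20 but-3-en-2-one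
Product: 21 (3aS,7S,8aR)-7-methyl-3-methylidene-6-[(1E)-3-oxobut-1-en-1-yl]-3,3a,4,7,8,8a-hexahydro-2H-cyclohepta[b]furan-2-one (the monomer)
Conditions: Pd(OAc)2 (10 mol %), PPh3 (20 mol %), Et3N, but-3-en-2-one (5 equiv), DMF, 50 °C
Reagents that add atoms: none
Why: Heck reaction of the vinyl triflate with the monosubstituted enone, used in excess and more reactive than the 1,1-disubstituted methylene lactone, should give the (E)-dienone side chain.

Step 14
Reactants: 21 the monomer (two molecules)
Product: 22 Diels–Alder dimer of 21: cyclohexene formed by the C3–C11′ and C5–C13′ bonds, spiro at C11′, C1=C2 double bond, acetyl on C3 (3S,5S,7S,8R,10S,11′R,7′S,8′R,10′S)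
Conditions: toluene (2 M), BHT (cat.), 100 °C, sealed tube
Reagents that add atoms: none
Why: Thermal Diels–Alder dimerization should join the dienone C5=C1–C2=C3 of one molecule to the exocyclic C11′=C13′ of another with ortho regiochemistry, in the carbonyl-exo mode usual for s-cis α-methylene lactones, on the dienophile face syn to H7′ (away from C6′) and on the exposed outer face of the chair cycloheptene diene (syn to H7), which together set 3S, 5S and 11′R.

Step 15
Reactants: 22 Diels–Alder dimer of 21
Product: 24 the target CNP0168949.4 (1-hydroxy-2-ene dimer; 1R,5S,7S,8R,10S,11′R,7′S,8′R,10′S), via hydroperoxide 23 (not isolated)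
Conditions: O2 (1 atm), DBU (0.3 equiv), THF, 0 °C; then Me2S, rt
Reagents that add atoms: dioxygen, O=O
Why: γ-Oxygenation of a dienolate (base-mediated autoxidation of a β,γ-unsaturated ketone) should start at the doubly activated C3–H, take up O2 at C1 on the face opposite the C5–C13′ bond and the C10 methyl (cis ring fusion, 1R) with the double bond moving to C2=C3, and dimethyl sulfide then reduces the hydroperoxide.

Compound list
1 | 3-methylbut-3-en-2-one | CC(=O)C(C)=C | starting material
2 | 3-methyl-2-[tri(propan-2-yl)silyloxy]buta-1,3-diene | C=C(O[Si](C(C)C)(C(C)C)C(C)C)C(C)=C | intermediate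
3 | 2,2-dimethyl-1,3-dioxan-5-one | CC1(C)OCC(=O)CO1 | starting material
4 | 2,2-dimethyl-5-(triethylsilyloxy)-4H-1,3-dioxine | CC1(C)OCC(O[Si](CC)(CC)CC)=CO1 | intermediate
5 | 2-(triethylsilyloxy)prop-2-enal | C=C(O[Si](CC)(CC)CC)C=O | intermediate
6 | 3-methyl-1-(triethylsilyloxy)-4-[tri(propan-2-yl)silyloxy]cyclohex-3-ene-1-carbaldehyde (racemic) | O=CC1(O[Si](CC)(CC)CC)CCC(O[Si](C(C)C)(C(C)C)C(C)C)=C(C)C1 | intermediate
7 | 4-methyl-2-(triethylsilyloxy)-5-[tri(propan-2-yl)silyloxy]cyclohept-4-en-1-one (racemic) | O=C1CCC(O[Si](C(C)C)(C(C)C)C(C)C)=C(C)CC1O[Si](CC)(CC)CC | intermediate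
8 | ethyl 2-(triphenyl-λ5-phosphanylidene)acetate | CCOC(=O)C=P(c1ccccc1)(c1ccccc1)c1ccccc1 | starting material
9 | ethyl (2E)-2-[4-methyl-2-(triethylsilyloxy)-5-[tri(propan-2-yl)silyloxy]cyclohept-4-en-1-ylidene]acetate (racemic) | CCOC(=O)/C=C1\CCC(O[Si](C(C)C)(C(C)C)C(C)C)=C(C)CC1O[Si](CC)(CC)CC | intermediate
10 | ethyl (2E)-2-[2-hydroxy-4-methyl-5-[tri(propan-2-yl)silyloxy]cyclohept-4-en-1-ylidene]acetate (racemic) | CCOC(=O)/C=C1\CCC(O[Si](C(C)C)(C(C)C)C(C)C)=C(C)CC1O | intermediate
11 | ethyl (2E)-2-[4-methyl-2-oxo-5-[tri(propan-2-yl)silyloxy]cyclohept-4-en-1-ylidene]acetate | CCOC(=O)/C=C1\CCC(O[Si](C(C)C)(C(C)C)C(C)C)=C(C)CC1=O | intermediate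
12 | ethyl (2E)-2-[(2R)-2-hydroxy-4-methyl-5-[tri(propan-2-yl)silyloxy]cyclohept-4-en-1-ylidene]acetate | CCOC(=O)/C=C1\CCC(O[Si](C(C)C)(C(C)C)C(C)C)=C(C)C[C@H]1O | intermediate
13 | ethyl 2-[(1S,2R)-2-hydroxy-4-methyl-5-[tri(propan-2-yl)silyloxy]cyclohept-4-en-1-yl]acetate | CCOC(=O)C[C@@H]1CCC(O[Si](C(C)C)(C(C)C)C(C)C)=C(C)C[C@H]1O | intermediate
14 | ethyl 2-[(1S,2R)-2-hydroxy-4-methyl-5-oxocycloheptyl]acetate (both C4 epimers) | CCOC(=O)C[C@@H]1CCC(=O)C(C)C[C@H]1O | intermediate
15 | (3aS,7S,8aR)-7-methyl-3a,4,5,7,8,8a-hexahydro-2H-cyclohepta[b]furan-2,6(3H)-dione | C1C(=O)O[C@@H]2C[C@H](C)C(=O)CC[C@@H]12 | intermediate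
16 | (3aS,7S,8aR)-7-methyl-2-oxo-3,3a,4,7,8,8a-hexahydro-2H-cyclohepta[b]furan-6-yl trifluoromethanesulfonate | C1C(=O)O[C@@H]2C[C@H](C)C(OS(=O)(=O)C(F)(F)F)=CC[C@@H]12 | intermediate
17 | (3aS,7S,8aR)-3-[(dimethylamino)methyl]-7-methyl-2-oxo-3,3a,4,7,8,8a-hexahydro-2H-cyclohepta[b]furan-6-yl trifluoromethanesulfonate (C3 epimers) | CN(C)CC1C(=O)O[C@@H]2C[C@H](C)C(OS(=O)(=O)C(F)(F)F)=CC[C@@H]12 | intermediate
18 | N,N,N-trimethyl-1-[(3aS,7S,8aR)-7-methyl-2-oxo-6-(trifluoromethanesulfonyloxy)-3,3a,4,7,8,8a-hexahydro-2H-cyclohepta[b]furan-3-yl]methanaminium iodide | C[N+](C)(C)CC1C(=O)O[C@@H]2C[C@H](C)C(OS(=O)(=O)C(F)(F)F)=CC[C@@H]12.[I-] | intermediate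
19 | (3aS,7S,8aR)-7-methyl-3-methylidene-2-oxo-3,3a,4,7,8,8a-hexahydro-2H-cyclohepta[b]furan-6-yl trifluoromethanesulfonate | C=C1C(=O)O[C@@H]2C[C@H](C)C(OS(=O)(=O)C(F)(F)F)=CC[C@@H]12 | intermediate
20 | but-3-en-2-one | CC(=O)C=C | starting material
21 | (3aS,7S,8aR)-7-methyl-3-methylidene-6-[(1E)-3-oxobut-1-en-1-yl]-3,3a,4,7,8,8a-hexahydro-2H-cyclohepta[b]furan-2-one | C=C1C(=O)O[C@@H]2C[C@H](C)C(/C=C/C(C)=O)=CC[C@@H]12 | intermediate
22 | Diels–Alder dimer of 21 (C3–C11′ and C5–C13′ bonds, C1=C2, 3-acetyl; 3S,5S,7S,8R,10S,11′R,7′S,8′R,10′S) | C=C1C(=O)O[C@@H]2C[C@H](C)C3=C[C@H](C(C)=O)[C@]4(C[C@@H]3C[C@@H]12)C(=O)O[C@@H]1C[C@H](C)C(/C=C/C(C)=O)=CC[C@H]14 | intermediate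
23 | C1 hydroperoxide of the target (1-hydroperoxy-2-ene dimer; 1R,5S,11′R) | C=C1C(=O)O[C@@H]2C[C@H](C)[C@]3(OO)C=C(C(C)=O)[C@]4(C[C@@H]3C[C@@H]12)C(=O)O[C@@H]1C[C@H](C)C(/C=C/C(C)=O)=CC[C@H]14 | intermediate
24 | CNP0168949.4 (1-hydroxy-2-ene dimer; 1R,5S,7S,8R,10S,11′R,7′S,8′R,10′S) | C=C1C(=O)O[C@@H]2C[C@H](C)[C@]3(O)C=C(C(C)=O)[C@]4(C[C@@H]3C[C@@H]12)C(=O)O[C@@H]1C[C@H](C)C(/C=C/C(C)=O)=CC[C@H]14 | target

Total step count: 15
Longest linear sequence: 14 steps (from 3 through steps 2 to 15)

Steps most likely to fail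

Step 4. The cascade may stall before ring enlargement, or the electron-rich diene may be consumed by open-chain Mukaiyama-type addition and desilylation under the Lewis acid. The fallback sets out from 2 and 5 and comes back to the route at 7. It separates the two bond-forming events: a Lewis acid-free thermal Diels–Alder reaction (toluene, 80 °C) should give the para adduct 6, which is isolated. A dedicated α-ketol ring expansion of 6 (Me2AlCl, 20 mol %, CH2Cl2, −78 °C) then moves C9 from C7 to C8 and transfers the silyl group. No compound outside the list is made.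

Step 10. Equilibration at C10 may discriminate poorly between the two epimers of the flexible cycloheptanone, leaving a mixture. The fallback sets out from 15 (as the C10 epimer mixture) and comes back at 15. It replaces thermodynamic control by catalyst-controlled kinetic protonation. Me3SiCl, Et3N, DMF at 80 °C should convert the mixture into the more substituted silyl enol ether (3aS,8aR)-7-methyl-6-(trimethylsilyloxy)-3,3a,4,5,8,8a-hexahydro-2H-cyclohepta[b]furan-2-one F1, in which C10 is planar. F1 is then protonated with 2,6-dimethylphenol in the presence of the complex of SnCl4 and 2′-methoxy-1,1′-binaphthalen-2-ol (10 mol %; the antipode that delivers 10S is chosen) in toluene at −78 °C.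

Step 14. The dimerization may go beyond the dimer, because 22 still carries a dienone and a methylene lactone, and may divert into a hetero-Diels–Alder mode through the enone of the dienophile partner, besides incomplete facial discrimination. The fallback sets out from 21 and 19 and comes back at 22. Diene 21 is heated with an excess of triflate 19 (3 equiv, toluene, 100 °C), which can act only as dienophile. This should give the cross-adduct, the analogue of 22 in which the C1′ oxobutenyl chain is replaced by a trifluoromethanesulfonyloxy group F2. Heck coupling of F2 with 20 (Pd(OAc)2, PPh3, Et3N, DMF, 50 °C) then installs the second side chain.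

Further compounds
F0 | step 4 | none | none
F1 | step 10 | (3aS,8aR)-7-methyl-6-(trimethylsilyloxy)-3,3a,4,5,8,8a-hexahydro-2H-cyclohepta[b]furan-2-one | C1C(=O)O[C@@H]2CC(C)=C(O[Si](C)(C)C)CC[C@@H]12
F2 | step 14 | cross Diels–Alder adduct of 21 (diene) and 19 (dienophile): analogue of 22 with OSO2CF3 on C1′ in place of the oxobutenyl chain | C=C1C(=O)O[C@@H]2C[C@H](C)C3=C[C@H](C(C)=O)[C@]4(C[C@@H]3C[C@@H]12)C(=O)O[C@@H]1C[C@H](C)C(OS(=O)(=O)C(F)(F)F)=CC[C@H]14
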